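**Retrosynthetic overview**

1. Numbering used: dienone C1 (C=O), C2 (allyl), C3 (H), C4 (OMe and side chain), C5 (OMe), C6 (H); side chain C8 (CHMe), C7 (CH2Ar). The enabling feature is that C5(OMe)=C6–C1(=O) is a vinylogous methyl ester, i.e. the methanol adduct of an ynone, and that C4 is fully substituted between C3 and C5, so a C3 aldehyde cannot enolise, the ynone cannot isomerise and the ring cannot aromatise.
2. Key disconnection: C1–C6 and C2=C3 (with C5–OMe) in one pot from alkynal 16, pent-4-enoyl chloride and methanol (acyl Sonogashira coupling, oxa-Michael addition, aldol condensation).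
3. Alkynal 16 comes from a temporary gamma-aryl butyrolactone: its alpha carbon (future C4) is alkylated anti to the beta methyl (future C8), then the benzylic C7–O bond is hydrogenolysed. The lactone C=O becomes alkyne carbon C5 and the introduced CH(OMe)2 becomes aldehyde C3.
4. C8 (and the sacrificial C7 carbinol) come from a catalytic asymmetric syn-crotylboration of silylated vanillin.
5. Ring order: temporary butyrolactone closed in step 4 and opened in step 8; cyclohexadienone ring closed in step 12.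

Key step: step 12

Remark: Ar = 3-methoxy-4-[(triisopropylsilyl)oxy]phenyl; the target SMILES is read as 4S (ring) and 2R (side chain); compounds 1, 3 and 17 and all reagents are taken as commercial.

Step 1
Reactants: 1 vanillin
Product: 2 3-methoxy-4-[(triisopropylsilyl)oxy]benzaldehyde (ArCHO)
Conditions: i-Pr3SiCl, imidazole, DMF, rt
Reagents that add atoms: chlorotriisopropylsilane, CC(C)[Si](Cl)(C(C)C)C(C)C
Why: Imidazole-mediated silylation of the phenol (silyl ether protection) should install a bulky aryl silyl ether that tolerates amide bases, hydrogenation, hydrides and K2CO3/MeOH.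

Step 2
Reactants: 2 ArCHO; 3 2-[(2Z)-but-2-en-1-yl]-4,4,5,5-tetramethyl-1,3,2-dioxaborolane
Product: 4 (1R,2S)-1-Ar-2-methylbut-3-en-1-ol
Conditions: (R)-TRIP phosphoric acid [(R)-3,3'-bis(2,4,6-triisopropylphenyl)-1,1'-binaphthyl-2,2'-diyl hydrogen phosphate] (5 mol%), 4 Å MS, toluene, −30 °C; aq. NaHCO3 work-up
Reagents that add atoms: none
Why: Chiral phosphoric acid-catalysed crotylboration through a closed chair transition state should transfer the (Z)-geometry into the syn relationship, while the acid antipode that directs re-face attack (taken to be R; otherwise its mirror image is used) sets the absolute configuration and thereby the future C8 methyl centre, the carbinol centre being temporary.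

Step 3
Reactants: 4 (1R,2S)-1-Ar-2-methylbut-3-en-1-ol
Product: 5 (1R,2S)-1-Ar-2-methylbutane-1,4-diol
Conditions: 9-BBN (2.2 equiv), THF, 0 °C to rt; then 30% H2O2, aq. NaOAc, 0 °C to rt
Reagents that add atoms: hydrogen peroxide, OO
Why: Anti-Markovnikov hydroboration of the terminal alkene by the bulky borane followed by C–B oxidation with retention (hydroboration–oxidation) should give the primary alcohol without touching a stereocentre.

Step 4
Reactants: 5 (1R,2S)-1-Ar-2-methylbutane-1,4-diol
Product: 7 (4S,5R)-5-Ar-4-methyloxolan-2-one (cis lactone), via lactol 6 (not isolated)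
Conditions: TEMPO (20 mol%), PhI(OAc)2 (2.5 equiv), CH2Cl2, rt
Reagents that add atoms: none
Why: Nitroxyl-catalysed oxidation is selective for the primary alcohol, the aldehyde is trapped by the benzylic hydroxyl as a lactol and this is oxidised on to the lactone (oxidative lactonisation) without epimerisation.

Step 5
Reactants: 7 (4S,5R)-5-Ar-4-methyloxolan-2-one
Product: 8 (4S,5R)-5-Ar-3-hydroxy-4-methyloxolan-2-one (C3 epimers; mainly 3S)
Conditions: NaN(SiMe3)2, THF, −78 °C; 2-(benzenesulfonyl)-3-phenyloxaziridine, −78 °C; AcOH quench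
Reagents that add atoms: 2-(benzenesulfonyl)-3-phenyloxaziridine, O=S(=O)(c1ccccc1)N1OC1c1ccccc1
Why: Electrophilic hydroxylation of the lactone enolate by the N-sulfonyloxaziridine (Davis oxidation) should occur mainly anti to the C4 methyl, and the configuration of this carbon is irrelevant because it is made planar again in step 7.

Step 6
Reactants: 8 (4S,5R)-5-Ar-3-hydroxy-4-methyloxolan-2-one
Product: 9 (4R,5R)-5-Ar-3-methoxy-4-methyloxolan-2-one (C3 epimers)
Conditions: MeI (excess), Ag2O, 4 Å MS, MeCN, rt to 40 °C, dark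
Reagents that add atoms: iodomethane, CI
Why: Purdie methylation (Ag2O-assisted SN2 on iodomethane) should etherify the secondary alcohol under non-basic conditions that leave the lactone and the aryl silyl ether intact.

Step 7
Reactants: 9 (4R,5R)-5-Ar-3-methoxy-4-methyloxolan-2-one
Product: 11 (3S,4R,5R)-5-Ar-3-(dimethoxymethyl)-3-methoxy-4-methyloxolan-2-one, via silyl ketene acetal 10 (not isolated)
Conditions: LiN(SiMe3)2, THF, −78 °C; Me3SiCl; solvent exchange to CH2Cl2; HC(OMe)3, Me3SiOTf (10 mol%), −78 to −40 °C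
Reagents that add atoms: trimethyl orthoformate, COC(OC)OC
Why: In this Mukaiyama-type alkylation the planar silyl ketene acetal should attack the dimethoxycarbenium ion on the face anti to the adjacent methyl and the cis aryl group, which sets the quaternary centre (future C4) with CH(OMe)2 trans and OMe cis to methyl and makes both C3 epimers of 9 converge.

Step 8
Reactants: 11 (3S,4R,5R)-5-Ar-3-(dimethoxymethyl)-3-methoxy-4-methyloxolan-2-one
Product: 12 (2S,3R)-4-Ar-2-(dimethoxymethyl)-2-methoxy-3-methylbutanoic acid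
Conditions: H2 (3 atm), 10% Pd on carbon, EtOAc/MeOH, rt
Reagents that add atoms: none
Why: Hydrogenolysis of the benzylic C–O bond of the electron-rich gamma-aryl lactone should open the temporary ring and turn the auxiliary carbinol carbon into the C7 methylene, neither remaining stereocentre being involved.

Step 9
Reactants: 12 (2S,3R)-4-Ar-2-(dimethoxymethyl)-2-methoxy-3-methylbutanoic acid
Product: 13 methyl (2S,3R)-4-Ar-2-(dimethoxymethyl)-2-methoxy-3-methylbutanoate
Conditions: Me3SiCHN2, toluene/MeOH (4:1), 0 °C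
Reagents that add atoms: trimethylsilyldiazomethane, C[Si](C)(C)C=[N+]=[N-]
Why: O-Methylation of the carboxylic acid by the diazoalkane (diazomethane-type esterification) needs no attack at the hindered neopentylic carbonyl and should therefore be clean.

Step 10
Reactants: 13 methyl (2S,3R)-4-Ar-2-(dimethoxymethyl)-2-methoxy-3-methylbutanoate
Product: 15 (3R,4R)-5-Ar-3-(dimethoxymethyl)-3-methoxy-4-methylpent-1-yne, via aldehyde 14 (not isolated)
Conditions: i-Bu2AlH (1.2 equiv), CH2Cl2, −78 °C; MeOH; then dimethyl (1-diazo-2-oxopropyl)phosphonate, K2CO3, MeOH, −78 °C to rt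
Reagents that add atoms: dimethyl (1-diazo-2-oxopropyl)phosphonate, CC(=O)C(=[N+]=[N-])P(=O)(OC)OC
Why: The alpha-methoxy ester should give a chelated aluminium hemiacetal that stops at the aldehyde stage, and the aldehyde, which has no alpha hydrogen and cannot epimerise, is homologated in the same flask by the Seyferth–Gilbert reaction with the Bestmann–Ohira reagent.

Step 11
Reactants: 15 (3R,4R)-5-Ar-3-(dimethoxymethyl)-3-methoxy-4-methylpent-1-yne
Product: 16 (2R,3R)-4-Ar-2-ethynyl-2-methoxy-3-methylbutanal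
Conditions: CF3CO2H/H2O (4:1), CH2Cl2, 0 °C to rt; used crude
Reagents that add atoms: water, O
Why: Acid-catalysed acetal hydrolysis via the oxocarbenium ion should unmask the aldehyde, the quaternary alpha carbon ruling out enolisation and the aryl silyl ether tolerating aqueous trifluoroacetic acid.

Step 12
Reactants: 16 (2R,3R)-4-Ar-2-ethynyl-2-methoxy-3-methylbutanal; 17 pent-4-enoyl chloride
Product: 21 (4S)-2-allyl-4-[(2R)-1-Ar-propan-2-yl]-4,5-dimethoxycyclohexa-2,5-dien-1-one, via ynone 18 (not isolated), via methoxy enone 19 (not isolated), via aldol 20 (not isolated)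
Conditions: 17 (1.2 equiv), PdCl2(PPh3)2 (2 mol%), CuI (4 mol%), Et3N (1.3 equiv), THF, rt, argon; then MeOH, K2CO3 (3 equiv), rt to 40 °C
Reagents that add atoms: methanol, CO
Why: Oxidative addition of the acid chloride to zerovalent palladium, transmetallation from the copper acetylide of 16 and reductive elimination give the ynone and with it the C1–C6 bond (acyl Sonogashira coupling); methoxide from K2CO3/MeOH then adds to C5, the beta carbon of the ynone (oxa-Michael addition), and the resulting enone is enolised at C2, its only acidic position, and adds to the aldehyde before E1cB loss of water creates the C2=C3 bond. The closest known reaction types are one-pot coupling–addition–cyclocondensation sequences of ynones and the aldol-condensation half of the Robinson annulation. The six-membered ring is closed by a 6-(enolexo)-exo-trig aldol addition. No stereocentre is formed, and C4 (no hydrogen) and C8 (not next to a carbonyl) cannot epimerise. The step needs regioselective methanol addition, which the ynone polarisation secures, and it needs the (E)-enone in which C4 and the acyl group are cis; the E and Z isomers interconvert by reversible methoxide addition, so the mixture is funnelled through the only isomer that can cyclise. Aromatisation, allene formation and enolisation of the aldehyde are all blocked by the fully substituted C4.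

Step 13
Reactants: 21 (4S)-2-allyl-4-[(2R)-1-Ar-propan-2-yl]-4,5-dimethoxycyclohexa-2,5-dien-1-one
Product: 22 (4S)-2-allyl-4-[(2R)-1-(4-hydroxy-3-methoxyphenyl)propan-2-yl]-4,5-dimethoxycyclohexa-2,5-dien-1-one (target)
Conditions: Bu4NF, AcOH (1:1), THF, 0 °C
Reagents that add atoms: none
Why: Fluoride should cleave the aryl Si–O bond (desilylation) while the acetic acid buffer keeps the cross-conjugated dienone away from free phenoxide or fluoride base, and any silyl ether already lost in step 12 would be the same product.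

**Compound list**

1 | vanillin (4-hydroxy-3-methoxybenzaldehyde) | O=Cc1ccc(O)c(OC)c1 | starting material
2 | 3-methoxy-4-[(triisopropylsilyl)oxy]benzaldehyde | O=Cc1ccc(O[Si](C(C)C)(C(C)C)C(C)C)c(OC)c1 | intermediate
3 | 2-[(2Z)-but-2-en-1-yl]-4,4,5,5-tetramethyl-1,3,2-dioxaborolane | C/C=C\CB1OC(C)(C)C(C)(C)O1 | starting material
4 | (1R,2S)-1-Ar-2-methylbut-3-en-1-ol | O[C@@H](c1ccc(O[Si](C(C)C)(C(C)C)C(C)C)c(OC)c1)[C@@H](C)C=C | intermediate
5 | (1R,2S)-1-Ar-2-methylbutane-1,4-diol | O[C@@H](c1ccc(O[Si](C(C)C)(C(C)C)C(C)C)c(OC)c1)[C@@H](C)CCO | intermediate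
6 | (4S,5R)-5-Ar-4-methyloxolan-2-ol (lactol, anomer mixture) | OC1O[C@@H](c2ccc(O[Si](C(C)C)(C(C)C)C(C)C)c(OC)c2)[C@@H](C)C1 | intermediate
7 | (4S,5R)-5-Ar-4-methyloxolan-2-one (cis lactone) | O=C1O[C@@H](c2ccc(O[Si](C(C)C)(C(C)C)C(C)C)c(OC)c2)[C@@H](C)C1 | intermediate
8 | (4S,5R)-5-Ar-3-hydroxy-4-methyloxolan-2-one (C3 epimers) | O=C1O[C@@H](c2ccc(O[Si](C(C)C)(C(C)C)C(C)C)c(OC)c2)[C@@H](C)C1O | intermediate
9 | (4R,5R)-5-Ar-3-methoxy-4-methyloxolan-2-one (C3 epimers) | O=C1O[C@@H](c2ccc(O[Si](C(C)C)(C(C)C)C(C)C)c(OC)c2)[C@@H](C)C1OC | intermediate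
10 | {[(4R,5R)-5-Ar-3-methoxy-4-methyl-4,5-dihydrofuran-2-yl]oxy}trimethylsilane | COC1=C(O[Si](C)(C)C)O[C@@H](c2ccc(O[Si](C(C)C)(C(C)C)C(C)C)c(OC)c2)[C@H]1C | intermediate
11 | (3S,4R,5R)-5-Ar-3-(dimethoxymethyl)-3-methoxy-4-methyloxolan-2-one | O=C1O[C@@H](c2ccc(O[Si](C(C)C)(C(C)C)C(C)C)c(OC)c2)[C@@H](C)[C@]1(OC)C(OC)OC | intermediate
12 | (2S,3R)-4-Ar-2-(dimethoxymethyl)-2-methoxy-3-methylbutanoic acid | COC(OC)[C@@](OC)([C@H](C)Cc1ccc(O[Si](C(C)C)(C(C)C)C(C)C)c(OC)c1)C(=O)O | intermediate
13 | methyl (2S,3R)-4-Ar-2-(dimethoxymethyl)-2-methoxy-3-methylbutanoate | COC(OC)[C@@](OC)([C@H](C)Cc1ccc(O[Si](C(C)C)(C(C)C)C(C)C)c(OC)c1)C(=O)OC | intermediate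
14 | (2R,3R)-4-Ar-2-(dimethoxymethyl)-2-methoxy-3-methylbutanal | COC(OC)[C@@](OC)([C@H](C)Cc1ccc(O[Si](C(C)C)(C(C)C)C(C)C)c(OC)c1)C=O | intermediate
15 | (3R,4R)-5-Ar-3-(dimethoxymethyl)-3-methoxy-4-methylpent-1-yne | COC(OC)[C@@](OC)([C@H](C)Cc1ccc(O[Si](C(C)C)(C(C)C)C(C)C)c(OC)c1)C#C | intermediate
16 | (2R,3R)-4-Ar-2-ethynyl-2-methoxy-3-methylbutanal | O=C[C@@](OC)([C@H](C)Cc1ccc(O[Si](C(C)C)(C(C)C)C(C)C)c(OC)c1)C#C | intermediate
17 | pent-4-enoyl chloride | C=CCCC(Cl)=O | starting material
18 | (2R)-2-[(2R)-1-Ar-propan-2-yl]-2-methoxy-5-oxonon-8-en-3-ynal | O=C[C@@](OC)([C@H](C)Cc1ccc(O[Si](C(C)C)(C(C)C)C(C)C)c(OC)c1)C#CC(=O)CCC=C | intermediate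
19 | (2R,3E)-2-[(2R)-1-Ar-propan-2-yl]-2,3-dimethoxy-5-oxonona-3,8-dienal | O=C[C@@](OC)([C@H](C)Cc1ccc(O[Si](C(C)C)(C(C)C)C(C)C)c(OC)c1)/C(OC)=C\C(=O)CCC=C | intermediate
20 | (4S)-6-allyl-4-[(2R)-1-Ar-propan-2-yl]-5-hydroxy-3,4-dimethoxycyclohex-2-en-1-one (C5/C6 mixture) | C=CCC1C(O)[C@@](OC)([C@H](C)Cc2ccc(O[Si](C(C)C)(C(C)C)C(C)C)c(OC)c2)C(OC)=CC1=O | intermediate
21 | (4S)-2-allyl-4-[(2R)-1-Ar-propan-2-yl]-4,5-dimethoxycyclohexa-2,5-dien-1-one | C=CCC1=C[C@@](OC)([C@H](C)Cc2ccc(O[Si](C(C)C)(C(C)C)C(C)C)c(OC)c2)C(OC)=CC1=O | intermediate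
22 | (4S)-2-allyl-4-[(2R)-1-(4-hydroxy-3-methoxyphenyl)propan-2-yl]-4,5-dimethoxycyclohexa-2,5-dien-1-one | C=CCC1=C[C@@](OC)([C@H](C)Cc2ccc(O)c(OC)c2)C(OC)=CC1=O | target

**Step count and risks**

Total step count: 13. Longest linear sequence: 13 steps (vanillin 1 to target 22).

Steps most likely to fail:

Step 12. Methoxide may add to the hindered aldehyde and trigger loss of the formyl group by retro-Claisen-type C3–C4 cleavage, or enolisation at C2 may be too slow so that the sequence stalls at the open-chain enone. The fallback sets out from 15 and comes back at 21. Acetal 15 would be coupled with 17 under the same PdCl2(PPh3)2/CuI/Et3N conditions to give the ynone acetal F1. K2CO3/MeOH would add methanol to give the (E)-beta-methoxy enone acetal F2. Kinetic enolisation (LiN(SiMe3)2, Me3SiCl, THF, −78 °C) would give the 2-silyloxy diene F3. Catalytic Me3SiOTf (CH2Cl2, −78 °C) would ionise the dimethyl acetal and close the ring by an intramolecular Mukaiyama aldol addition to the cyclic beta-methoxy ketone F4, from which DBU would eliminate methanol to give 21. No free aldehyde meets base in this variant, and step 11 is not needed.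

Step 7. Attack of the hindered, tetrasubstituted ketene acetal on the dimethoxycarbenium ion may be slow or show poor facial selectivity. The fallback sets out from 9 and comes back at 11. The lithium enolate of 9 (LiN(SiMe3)2, THF, −78 °C) would be treated with gaseous formaldehyde to give, by aldol addition anti to the methyl group, the hydroxymethyl lactone F5. Dess–Martin oxidation would give the formyl lactone F6, and HC(OMe)3/MeOH with catalytic TsOH would convert it into 11.

Step 10. The ester may be over-reduced to the primary alcohol, or homologation of the neopentylic aldehyde may be so slow that K2CO3/MeOH begins to cleave the aryl silyl ether. The fallback sets out from 13 and comes back at 15. LiAlH4 (THF, 0 °C) would give the primary alcohol F7, and Swern oxidation would give aldehyde 14, this time isolated. CBr4/PPh3 (CH2Cl2, 0 °C) would give the dibromoalkene F8, and n-BuLi (2.2 equiv, THF, −78 °C) followed by an aqueous quench would give 15 (Corey–Fuchs sequence).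

**Further compounds**

F1 | step 12 | (2R)-2-[(2R)-1-Ar-propan-2-yl]-1,1,2-trimethoxynon-8-en-3-yn-5-one | COC(OC)[C@@](OC)([C@H](C)Cc1ccc(O[Si](C(C)C)(C(C)C)C(C)C)c(OC)c1)C#CC(=O)CCC=C
F2 | step 12 | (2R,3E)-2-[(2R)-1-Ar-propan-2-yl]-1,1,2,3-tetramethoxynona-3,8-dien-5-one | COC(OC)[C@@](OC)([C@H](C)Cc1ccc(O[Si](C(C)C)(C(C)C)C(C)C)c(OC)c1)/C(OC)=C\C(=O)CCC=C
F3 | step 12 | (2R,3E)-2-[(2R)-1-Ar-propan-2-yl]-1,1,2,3-tetramethoxy-5-(trimethylsilyloxy)nona-3,5,8-triene | COC(OC)[C@@](OC)([C@H](C)Cc1ccc(O[Si](C(C)C)(C(C)C)C(C)C)c(OC)c1)/C(OC)=C\C(O[Si](C)(C)C)=CCC=C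
F4 | step 12 | (4S)-6-allyl-4-[(2R)-1-Ar-propan-2-yl]-3,4,5-trimethoxycyclohex-2-en-1-one (C5/C6 mixture) | C=CCC1C(OC)[C@@](OC)([C@H](C)Cc2ccc(O[Si](C(C)C)(C(C)C)C(C)C)c(OC)c2)C(OC)=CC1=O
F5 | step 7 | (3S,4R,5R)-5-Ar-3-(hydroxymethyl)-3-methoxy-4-methyloxolan-2-one | O=C1O[C@@H](c2ccc(O[Si](C(C)C)(C(C)C)C(C)C)c(OC)c2)[C@@H](C)[C@]1(OC)CO
F6 | step 7 | (3S,4R,5R)-5-Ar-3-methoxy-4-methyl-2-oxooxolane-3-carbaldehyde | O=C1O[C@@H](c2ccc(O[Si](C(C)C)(C(C)C)C(C)C)c(OC)c2)[C@@H](C)[C@]1(OC)C=O
F7 | step 10 | (2R,3R)-4-Ar-2-(dimethoxymethyl)-2-methoxy-3-methylbutan-1-ol | COC(OC)[C@@](OC)([C@H](C)Cc1ccc(O[Si](C(C)C)(C(C)C)C(C)C)c(OC)c1)CO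
F8 | step 10 | (3R,4R)-5-Ar-1,1-dibromo-3-(dimethoxymethyl)-3-methoxy-4-methylpent-1-ene | COC(OC)[C@@](OC)([C@H](C)Cc1ccc(O[Si](C(C)C)(C(C)C)C(C)C)c(OC)c1)C=C(Br)Br
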